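**Retrosynthetic overview**
- The target is reached by hydrogenolysis of one benzyl ether and one benzyl ester, preceded by hydrolysis of two dioxolanes that mask the side-chain ketones.
- The depside ester C(=O)–OAr is cut next (Steglich esterification) into an A-ring acid (2-OBn, 4-OMe, ketal arm) and a B-ring phenol (benzyl ester, 2-OMe, 4-OH, ketal arm).
- Each 2-oxoheptyl arm comes from lateral (benzylic) lithiation of an orsellinate methyl ester and acylation with the Weinreb amide of hexanoic acid.
- The two O-patterns come from sparassol (A) and from regioselective 4-O-benzylation then 2-O-methylation of methyl orsellinate (B).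
- No ring is built: both benzene rings are bought. Only the two temporary dioxolanes are closed (steps 3 and 7) and reopened (step 12).

**Assumption:** the target has no stereocentre (it is achiral), so no stereocontrol is needed; sparassol, methyl orsellinate and N-methoxy-N-methylhexanamide are taken as catalogue compounds.

**A-ring acid (steps 1–4)**

Step 1
Reactants: 1 methyl 2-hydroxy-4-methoxy-6-methylbenzoate (sparassol); 2 benzyl bromide
Product: 3 methyl 2-(benzyloxy)-4-methoxy-6-methylbenzoate
Conditions: BnBr (1.2 equiv), K2CO3, DMF, 60 °C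
Reagents that add atoms: benzyl bromide BrCc1ccccc1
Why: Williamson ether synthesis on the chelated phenol; benzyl is chosen because it survives LDA and KOH and leaves in the final hydrogenolysis.

Step 2
Reactants: 3 methyl 2-(benzyloxy)-4-methoxy-6-methylbenzoate; 4 N-methoxy-N-methylhexanamide
Product: 6 methyl 2-(benzyloxy)-4-methoxy-6-(2-oxoheptyl)benzoate, via benzylic organolithium 5 (not isolated)
Conditions: LDA (1.3 equiv), THF, −78 °C, 20 min; then 4 (1.3 equiv), −78 °C, 1 h; AcOH quench at −78 °C
Reagents that add atoms: N-methoxy-N-methylhexanamide CCCCCC(=O)N(C)OC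
Why: Lateral lithiation of the methyl group ortho to the ester followed by Weinreb ketone synthesis, which stops cleanly at the ketone without over-addition.

Step 3
Reactants: 6 methyl 2-(benzyloxy)-4-methoxy-6-(2-oxoheptyl)benzoate; 7 1,2-bis(trimethylsilyloxy)ethane
Product: 8 methyl 2-(benzyloxy)-4-methoxy-6-[(2-pentyl-1,3-dioxolan-2-yl)methyl]benzoate
Conditions: (TMSOCH2)2 (2 equiv), TMSOTf (5 mol%), CH2Cl2, −78 → −20 °C; pyridine quench
Reagents that add atoms: 1,2-bis(trimethylsilyloxy)ethane C[Si](C)(C)OCCO[Si](C)(C)C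
Why: Noyori ketalization under aprotic low-temperature conditions masks the ketone, so that its enol cannot later attack the activated carboxyl and close an isocoumarin.

Step 4
Reactants: 8 methyl 2-(benzyloxy)-4-methoxy-6-[(2-pentyl-1,3-dioxolan-2-yl)methyl]benzoate; 9 potassium hydroxide
Product: 10 2-(benzyloxy)-4-methoxy-6-[(2-pentyl-1,3-dioxolan-2-yl)methyl]benzoic acid
Conditions: KOH (10 equiv), DMSO–H2O (4:1), 90 °C; then cold 1 M HCl to pH 4, extract at once
Reagents that add atoms: potassium hydroxide [K+].[OH-]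
Why: Forced saponification of the di-ortho-substituted ester is safe because the dioxolane, benzyl ether and methyl ether are all base-stable and no free ketone is present to condense.

**B-ring phenol (steps 5–10)**

Step 5
Reactants: 11 methyl 2,4-dihydroxy-6-methylbenzoate (methyl orsellinate); 2 benzyl bromide; 12 iodomethane
Product: 14 methyl 4-(benzyloxy)-2-methoxy-6-methylbenzoate, via mono-benzyl ether 13 (not isolated)
Conditions: BnBr (1.05 equiv), K2CO3 (4 equiv), acetone, reflux; then MeI (5 equiv), reflux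
Reagents that add atoms: benzyl bromide BrCc1ccccc1; iodomethane CI
Why: Sequential Williamson etherification: the free, more acidic 4-OH takes the single equivalent of benzyl bromide, and the chelated 2-OH is then methylated by excess iodomethane.

Step 6
Reactants: 14 methyl 4-(benzyloxy)-2-methoxy-6-methylbenzoate; 4 N-methoxy-N-methylhexanamide
Product: 16 methyl 4-(benzyloxy)-2-methoxy-6-(2-oxoheptyl)benzoate, via benzylic organolithium 15 (not isolated)
Conditions: LDA (1.3 equiv), THF, −78 °C, 20 min; then 4 (1.3 equiv), −78 °C, 1 h; AcOH quench at −78 °C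
Reagents that add atoms: N-methoxy-N-methylhexanamide CCCCCC(=O)N(C)OC
Why: Same lateral lithiation and Weinreb ketone synthesis as in step 2; the benzyl and methyl ethers are inert to LDA at −78 °C.

Step 7
Reactants: 16 methyl 4-(benzyloxy)-2-methoxy-6-(2-oxoheptyl)benzoate; 7 1,2-bis(trimethylsilyloxy)ethane
Product: 17 methyl 4-(benzyloxy)-2-methoxy-6-[(2-pentyl-1,3-dioxolan-2-yl)methyl]benzoate
Conditions: (TMSOCH2)2 (2 equiv), TMSOTf (5 mol%), CH2Cl2, −78 → −20 °C; pyridine quench
Reagents that add atoms: 1,2-bis(trimethylsilyloxy)ethane C[Si](C)(C)OCCO[Si](C)(C)C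
Why: Noyori ketalization removes the enolizable ketone, which would otherwise undergo Claisen-type cyclization during the saponification that follows.

Step 8
Reactants: 17 methyl 4-(benzyloxy)-2-methoxy-6-[(2-pentyl-1,3-dioxolan-2-yl)methyl]benzoate; 9 potassium hydroxide
Product: 18 4-(benzyloxy)-2-methoxy-6-[(2-pentyl-1,3-dioxolan-2-yl)methyl]benzoic acid
Conditions: KOH (10 equiv), DMSO–H2O (4:1), 90 °C; then cold 1 M HCl to pH 4, extract at once
Reagents that add atoms: potassium hydroxide [K+].[OH-]
Why: Saponification of the hindered methyl ester, with every other group base-stable as in step 4.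

Step 9
Reactants: 18 4-(benzyloxy)-2-methoxy-6-[(2-pentyl-1,3-dioxolan-2-yl)methyl]benzoic acid
Product: 19 4-hydroxy-2-methoxy-6-[(2-pentyl-1,3-dioxolan-2-yl)methyl]benzoic acid
Conditions: H2 (1 atm), 10% Pd/C, EtOAc, rt
Reagents that add atoms: none
Why: Catalytic hydrogenolysis of the aryl benzyl ether frees the 4-OH in an aprotic solvent that leaves the dioxolane intact.

Step 10
Reactants: 19 4-hydroxy-2-methoxy-6-[(2-pentyl-1,3-dioxolan-2-yl)methyl]benzoic acid; 2 benzyl bromide
Product: 20 benzyl 4-hydroxy-2-methoxy-6-[(2-pentyl-1,3-dioxolan-2-yl)methyl]benzoate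
Conditions: BnBr (1.05 equiv), KHCO3 (1.1 equiv), DMF, rt
Reagents that add atoms: benzyl bromide BrCc1ccccc1
Why: Chemoselective SN2 O-alkylation of the carboxylate, because hydrogencarbonate deprotonates the acid but not the phenol.

**Endgame (steps 11–13)**

Step 11
Reactants: 10 2-(benzyloxy)-4-methoxy-6-[(2-pentyl-1,3-dioxolan-2-yl)methyl]benzoic acid; 20 benzyl 4-hydroxy-2-methoxy-6-[(2-pentyl-1,3-dioxolan-2-yl)methyl]benzoate
Product: 21 benzyl 4-({2-(benzyloxy)-4-methoxy-6-[(2-pentyl-1,3-dioxolan-2-yl)methyl]benzoyl}oxy)-2-methoxy-6-[(2-pentyl-1,3-dioxolan-2-yl)methyl]benzoate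
Conditions: DCC (1.3 equiv), DMAP (0.3 equiv), CH2Cl2, 0 °C → rt
Reagents that add atoms: none
Why: Steglich esterification of the unhindered 4-OH with the carbodiimide-activated acid; the masked ketone and the benzylated 2-OH leave the phenol as the only nucleophile.

Step 12
Reactants: 21 the bis-dioxolane depside benzyl ester; 22 water
Product: 23 benzyl 4-{[2-(benzyloxy)-4-methoxy-6-(2-oxoheptyl)benzoyl]oxy}-2-methoxy-6-(2-oxoheptyl)benzoate
Conditions: 2 M aq HCl–THF (1:4), rt; neutral work-up without base wash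
Reagents that add atoms: water O
Why: Acid-catalysed acetal hydrolysis frees both ketones, and base is avoided because an enolate of the A-ring ketone would expel the phenol and close an isocoumarin.

Step 13
Reactants: 23 benzyl 4-{[2-(benzyloxy)-4-methoxy-6-(2-oxoheptyl)benzoyl]oxy}-2-methoxy-6-(2-oxoheptyl)benzoate
Product: 24 4-{[2-hydroxy-4-methoxy-6-(2-oxoheptyl)benzoyl]oxy}-2-methoxy-6-(2-oxoheptyl)benzoic acid (target)
Conditions: H2 (1 atm), 10% Pd/C, EtOAc, rt
Reagents that add atoms: none
Why: Neutral catalytic hydrogenolysis removes the benzyl ether and benzyl ester together, leaving the aryl ester and the dialkyl ketones untouched; there is no stereocentre to set.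

**Compound list**
1 | methyl 2-hydroxy-4-methoxy-6-methylbenzoate (sparassol) | COC(=O)c1c(C)cc(OC)cc1O | starting material
2 | benzyl bromide | BrCc1ccccc1 | starting material
3 | methyl 2-(benzyloxy)-4-methoxy-6-methylbenzoate | COC(=O)c1c(C)cc(OC)cc1OCc1ccccc1 | intermediate
4 | N-methoxy-N-methylhexanamide | CCCCCC(=O)N(C)OC | starting material
5 | [3-(benzyloxy)-5-methoxy-2-(methoxycarbonyl)phenyl]methyllithium | COC(=O)c1c(C[Li])cc(OC)cc1OCc1ccccc1 | intermediate
6 | methyl 2-(benzyloxy)-4-methoxy-6-(2-oxoheptyl)benzoate | CCCCCC(=O)Cc1cc(OC)cc(OCc2ccccc2)c1C(=O)OC | intermediate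
7 | 1,2-bis(trimethylsilyloxy)ethane | C[Si](C)(C)OCCO[Si](C)(C)C | starting material
8 | methyl 2-(benzyloxy)-4-methoxy-6-[(2-pentyl-1,3-dioxolan-2-yl)methyl]benzoate | CCCCCC1(Cc2cc(OC)cc(OCc3ccccc3)c2C(=O)OC)OCCO1 | intermediate
9 | potassium hydroxide | [K+].[OH-] | starting material
10 | 2-(benzyloxy)-4-methoxy-6-[(2-pentyl-1,3-dioxolan-2-yl)methyl]benzoic acid | CCCCCC1(Cc2cc(OC)cc(OCc3ccccc3)c2C(=O)O)OCCO1 | intermediate
11 | methyl 2,4-dihydroxy-6-methylbenzoate (methyl orsellinate) | COC(=O)c1c(C)cc(O)cc1O | starting material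
12 | iodomethane | CI | starting material
13 | methyl 4-(benzyloxy)-2-hydroxy-6-methylbenzoate | COC(=O)c1c(C)cc(OCc2ccccc2)cc1O | intermediate
14 | methyl 4-(benzyloxy)-2-methoxy-6-methylbenzoate | COC(=O)c1c(C)cc(OCc2ccccc2)cc1OC | intermediate
15 | [5-(benzyloxy)-3-methoxy-2-(methoxycarbonyl)phenyl]methyllithium | COC(=O)c1c(C[Li])cc(OCc2ccccc2)cc1OC | intermediate
16 | methyl 4-(benzyloxy)-2-methoxy-6-(2-oxoheptyl)benzoate | CCCCCC(=O)Cc1cc(OCc2ccccc2)cc(OC)c1C(=O)OC | intermediate
17 | methyl 4-(benzyloxy)-2-methoxy-6-[(2-pentyl-1,3-dioxolan-2-yl)methyl]benzoate | CCCCCC1(Cc2cc(OCc3ccccc3)cc(OC)c2C(=O)OC)OCCO1 | intermediate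
18 | 4-(benzyloxy)-2-methoxy-6-[(2-pentyl-1,3-dioxolan-2-yl)methyl]benzoic acid | CCCCCC1(Cc2cc(OCc3ccccc3)cc(OC)c2C(=O)O)OCCO1 | intermediate
19 | 4-hydroxy-2-methoxy-6-[(2-pentyl-1,3-dioxolan-2-yl)methyl]benzoic acid | CCCCCC1(Cc2cc(O)cc(OC)c2C(=O)O)OCCO1 | intermediate
20 | benzyl 4-hydroxy-2-methoxy-6-[(2-pentyl-1,3-dioxolan-2-yl)methyl]benzoate | CCCCCC1(Cc2cc(O)cc(OC)c2C(=O)OCc2ccccc2)OCCO1 | intermediate
21 | benzyl 4-({2-(benzyloxy)-4-methoxy-6-[(2-pentyl-1,3-dioxolan-2-yl)methyl]benzoyl}oxy)-2-methoxy-6-[(2-pentyl-1,3-dioxolan-2-yl)methyl]benzoate | CCCCCC1(Cc2cc(OC)cc(OCc3ccccc3)c2C(=O)Oc2cc(CC3(CCCCC)OCCO3)c(C(=O)OCc3ccccc3)c(OC)c2)OCCO1 | intermediate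
22 | water | O | starting material
23 | benzyl 4-{[2-(benzyloxy)-4-methoxy-6-(2-oxoheptyl)benzoyl]oxy}-2-methoxy-6-(2-oxoheptyl)benzoate | CCCCCC(=O)Cc1cc(OC)cc(OCc2ccccc2)c1C(=O)Oc1cc(CC(=O)CCCCC)c(C(=O)OCc2ccccc2)c(OC)c1 | intermediate
24 | 4-{[2-hydroxy-4-methoxy-6-(2-oxoheptyl)benzoyl]oxy}-2-methoxy-6-(2-oxoheptyl)benzoic acid | CCCCCC(=O)Cc1cc(OC)cc(O)c1C(=O)Oc1cc(CC(=O)CCCCC)c(C(=O)O)c(OC)c1 | target

**Step count and risks**

Total step count: 13 (the one-pot step 5 counted once). Longest linear sequence: 9 steps (11 → 24 through steps 5–13); the A branch adds steps 1–4 before the convergence in step 11.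

The three steps most likely to fail:

1. Step 3 (ketalization of 6). The Lewis acid may drive attack of the ketone enol on the neighbouring methyl ester, giving an isocoumarin faster than the dioxolane forms. The fallback sets out from 6. It is treated with propane-1,3-dithiol and BF3·OEt2 (0.3 equiv) in CH2Cl2 at −20 °C, where the sulfur nucleophile captures the activated ketone much faster than lactonization, to give methyl 2-(benzyloxy)-4-methoxy-6-[(2-pentyl-1,3-dithian-2-yl)methyl]benzoate F1. Oxidative trans-ketalization of this with PhI(OCOCF3)2 in MeCN containing excess ethylene glycol exchanges sulfur for oxygen without ever freeing the ketone. The fallback comes back to the route at 8.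

2. Step 11 (esterification of the di-ortho-substituted acid). Carbodiimide activation may stall at the N-acylurea. The fallback sets out from 10. It is converted with cyanuric fluoride and pyridine in CH2Cl2 at −10 °C into 2-(benzyloxy)-4-methoxy-6-[(2-pentyl-1,3-dioxolan-2-yl)methyl]benzoyl fluoride F2, an isolable acyl donor with a small leaving group that tolerates the acetal. This is then combined with 20 as its potassium phenoxide (K2CO3, MeCN, rt). The fallback comes back to the route at 21.

3. Step 12 (double deketalization next to the depside ester). The freed A-ring ketone may cyclize onto the aryl ester during hydrolysis, work-up or chromatography, expelling the B-ring phenol. The fallback sets out from 21 and inverts the order of the two unmasking operations, so that no keto depside has to be isolated. Hydrogenolysis (H2, Pd/C, EtOAc) first gives 4-({2-hydroxy-4-methoxy-6-[(2-pentyl-1,3-dioxolan-2-yl)methyl]benzoyl}oxy)-2-methoxy-6-[(2-pentyl-1,3-dioxolan-2-yl)methyl]benzoic acid F3. Its two dioxolanes are then hydrolysed as the last operation in AcOH–H2O–THF (3:1:1) at 35 °C, and the product is crystallized directly. The fallback comes back to the route at 24.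

**Further compounds**
F1 | step 3 | methyl 2-(benzyloxy)-4-methoxy-6-[(2-pentyl-1,3-dithian-2-yl)methyl]benzoate | CCCCCC1(Cc2cc(OC)cc(OCc3ccccc3)c2C(=O)OC)SCCCS1
F2 | step 11 | 2-(benzyloxy)-4-methoxy-6-[(2-pentyl-1,3-dioxolan-2-yl)methyl]benzoyl fluoride | CCCCCC1(Cc2cc(OC)cc(OCc3ccccc3)c2C(=O)F)OCCO1
F3 | step 12 | 4-({2-hydroxy-4-methoxy-6-[(2-pentyl-1,3-dioxolan-2-yl)methyl]benzoyl}oxy)-2-methoxy-6-[(2-pentyl-1,3-dioxolan-2-yl)methyl]benzoic acid | CCCCCC1(Cc2cc(OC)cc(O)c2C(=O)Oc2cc(CC3(CCCCC)OCCO3)c(C(=O)O)c(OC)c2)OCCO1
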